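**Plan**

- Numbering (longipinane): C1 ketone, C2=C3(CH3), bridgeheads C4 and C11, C5, C6(CH3)2, C7(O), C8, C9(O), C10(CH3). The cyclobutane is C4–C5–C11–C10; the seven-membered ring runs C10–C9–C8–C7–C6–C5–C4.
- Retrosynthesis: cut the two ester C–O bonds and the C1 oxygen; then C7–C8 and C9–C10 together, releasing C8–C9 as an acetaldehyde enol silane; then one C6 methyl and the exocyclic carbon on C10; then C4–C5 and C10–C11 (ketene plus alkene) back to an open-chain trienoic acid.
- Feature that allows the key event: the C7–C8–C9 bridge spans the two diagonal cyclobutane carbons C5 and C10 of a bicyclo[3.1.1]heptene. A C6–C7 aldehyde arm on C5 and an exocyclic vinyl sulfone at C10 therefore sit 1,3-diaxial, and both are electrophiles. A two-carbon unit that is a nucleophile at C8 and then an acyl radical at C9 closes the seven-membered ring between them.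
- Forward: ring-closing metathesis gives a lactone that fixes the Z-alkene; coupling gives the skipped trienoic acid; an intramolecular vinylketene [2+2] closes cyclobutane and cyclohexene together; the arm is built by hydroboration, oxidation and methylation; the key annulation closes the seven-membered ring and makes quaternary C10; then C9 reduction, desulfonylation to the C10 methyl, the two esters, and allylic oxidation to the enone.
- Stereochemistry: C4, C5, C11 relative from the suprafacial [2+2] on the E-alkene, absolute by resolution of the bicyclic ketone; C10 from the tether; C7 from the chiral acid catalyst; C9 from Corey–Bakshi–Shibata reduction; the epoxy acid from Sharpless epoxidation; the Z-enoate from angelic acid.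

Key step: step 10

Remark: which antipode of the acid catalyst gives the R carbinol at C7, and which chromatographic fraction is 11, would each be settled by one trial.

**Route**

Step 1
Reactants: 1 3-methylbut-3-enoic acid; 2 prop-2-en-1-ol
Product: 3 prop-2-en-1-yl 3-methylbut-3-enoate
Conditions: DCC, DMAP (cat.), CH2Cl2, 0 °C
Reagents that add atoms: none
Why: Steglich esterification at 0 °C joins acid and alcohol without moving the β,γ-double bond into conjugation.

Step 2
Reactants: 3 prop-2-en-1-yl 3-methylbut-3-enoate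
Product: 4 4-methyl-3,6-dihydro-2H-pyran-2-one
Conditions: second-generation Grubbs catalyst (cat.), CH2Cl2 (dilute), 40 °C
Reagents that add atoms: none
Why: Ring-closing metathesis between the monosubstituted and the 1,1-disubstituted alkene closes the six-membered lactone, whose ring holds the new trisubstituted alkene in the Z geometry needed in step 4.

Step 3
Reactants: 5 2-methylbut-1-en-3-yne; 4 4-methyl-3,6-dihydro-2H-pyran-2-one
Product: 7 (3Z,6E)-3,8-dimethylnona-3,6,8-trienoic acid, via dienylboronate 6 (not isolated)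
Conditions: catecholborane, neat, 70 °C; then 4, Pd(PPh3)4 (cat.), aq. K2CO3, THF, 50 °C; aq. HCl work-up
Reagents that add atoms: none
Why: Syn, anti-Markovnikov hydroboration of the terminal alkyne gives the E-dienylboronate, and Suzuki–Miyaura coupling through the π-allylpalladium carboxylate formed by ionisation of the allylic lactone C–O bond joins it to the unsubstituted allyl terminus, the Z-alkene being kept because syn/anti exchange would need a σ-bond to the fully substituted terminus.

Step 4
Reactants: 7 (3Z,6E)-3,8-dimethylnona-3,6,8-trienoic acid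
Product: 10 racemic 2-methyl-7-(prop-1-en-2-yl)bicyclo[3.1.1]hept-2-en-6-one, via acid chloride 8 (not isolated), via vinylketene 9 (not isolated)
Conditions: (COCl)2, DMF (cat.), CH2Cl2, 0 °C to rt; then slow addition to Et3N, toluene, 110 °C
Reagents that add atoms: none
Why: Dehydrochlorination of the β,γ-unsaturated acid chloride gives the Z-vinylketene, which should undergo the known intramolecular vinylketene–alkene [2+2] cycloaddition to bicyclo[3.1.1]heptenones, the ketene carbonyl carbon bonding to the inner alkene carbon C11 because positive charge at C5 is allylic, and the suprafacial addition to the E-alkene placing the isopropenyl group anti to the three-carbon bridge.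

Step 5
Reactants: 10 racemic 2-methyl-7-(prop-1-en-2-yl)bicyclo[3.1.1]hept-2-en-6-one
Product: 11 (1R,5R,7R)-2-methyl-7-(prop-1-en-2-yl)bicyclo[3.1.1]hept-2-en-6-one
Conditions: preparative supercritical-fluid chromatography, amylose tris(3,5-dimethylphenylcarbamate) phase, CO2/iPrOH
Reagents that add atoms: none
Why: Resolution of the rigid ketone on a polysaccharide chiral phase fixes the absolute configuration of C4, C5 and C11 for the rest of the route.

Step 6
Reactants: 11 (1R,5R,7R)-2-methyl-7-(prop-1-en-2-yl)bicyclo[3.1.1]hept-2-en-6-one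
Product: 12 2-methyl-6-[(phenylsulfonyl)methylidene]-7-(prop-1-en-2-yl)bicyclo[3.1.1]hept-2-ene
Conditions: (EtO)2P(O)CH2SO2Ph, NaH, THF, 0 °C to rt
Reagents that add atoms: diethyl [(phenylsulfonyl)methyl]phosphonate, CCOP(=O)(OCC)CS(=O)(=O)c1ccccc1
Why: Horner–Wadsworth–Emmons olefination of the strained, non-enolisable cyclobutanone installs the exocyclic vinyl sulfone whose sulfonyl-bearing carbon will become the C10 methyl, and both alkene isomers converge in step 10.

Step 7
Reactants: 12 2-methyl-6-[(phenylsulfonyl)methylidene]-7-(prop-1-en-2-yl)bicyclo[3.1.1]hept-2-ene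
Product: 13 2-{2-methyl-6-[(phenylsulfonyl)methylidene]bicyclo[3.1.1]hept-2-en-7-yl}propan-1-ol
Conditions: 9-BBN, THF, 0 °C to rt; then Me3NO, 60 °C
Reagents that add atoms: trimethylamine N-oxide, C[N+](C)(C)[O-]
Why: 9-BBN adds anti-Markovnikov to the 1,1-disubstituted isopropenyl group much faster than to the trisubstituted ring alkene or the electron-poor vinyl sulfone, and amine-oxide oxidation of the borane avoids alkaline peroxide, so the primary alcohol at C7 should result (the C6 centre formed here is erased in step 9).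

Step 8
Reactants: 13 2-{2-methyl-6-[(phenylsulfonyl)methylidene]bicyclo[3.1.1]hept-2-en-7-yl}propan-1-ol
Product: 14 2-{2-methyl-6-[(phenylsulfonyl)methylidene]bicyclo[3.1.1]hept-2-en-7-yl}propanal
Conditions: Dess–Martin periodinane, NaHCO3, CH2Cl2, 0 °C
Reagents that add atoms: none
Why: Dess–Martin oxidation converts the primary alcohol into the aldehyde under buffered conditions that leave both alkenes and the sulfone untouched.

Step 9
Reactants: 14 2-{2-methyl-6-[(phenylsulfonyl)methylidene]bicyclo[3.1.1]hept-2-en-7-yl}propanal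
Product: 15 2-methyl-2-{2-methyl-6-[(phenylsulfonyl)methylidene]bicyclo[3.1.1]hept-2-en-7-yl}propanal
Conditions: KOtBu, MeI, THF, −78 to 0 °C
Reagents that add atoms: iodomethane, CI
Why: Alkylation of the potassium enolate of the α-branched aldehyde with iodomethane makes C6 quaternary by a purely anionic path, which avoids a radical or cation at C6 that would open the adjacent cyclobutane.

Step 10
Reactants: 15 2-methyl-2-{2-methyl-6-[(phenylsulfonyl)methylidene]bicyclo[3.1.1]hept-2-en-7-yl}propanal; 16 tert-butyl(ethenyloxy)dimethylsilane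
Product: 18 (7R)-7-[(tert-butyldimethylsilyl)oxy]-10-[(phenylsulfonyl)methyl]-10-demethyl-longipin-2-en-9-one, via silyloxy aldehyde 17 (not isolated)
Conditions: chiral imidodiphosphorimidate Brønsted acid (IDPi, 1 mol %, the enantiomer that gives the 7R configuration), toluene, −60 °C, dark; then MeCN, (Bu4N)4[W10O32] (2 mol %), 390 nm, 20 °C, same flask
Reagents that add atoms: none
Why: Proposed new method: two catalytic cycles are relayed in one flask so that the enol silane acts as a two-carbon unit that is a nucleophile at C8 and then an acyl radical at C9: the silylated confined acid promotes a single Mukaiyama aldol addition of 16 to the neopentyl aldehyde (C7–C8, silyl group passing to O7) to give 17, and excited decatungstate then abstracts the new formyl hydrogen, the C9 acyl radical adds to C10 of the vinyl sulfone (C9–C10) and the α-sulfonyl radical takes the hydrogen back from the reduced photocatalyst. The closest known reactions are the catalytic asymmetric single aldolisation of acetaldehyde enol silanes with imidodiphosphorimidate acids and the decatungstate-photocatalysed hydroacylation (Giese addition of acyl radicals) of vinyl sulfones; their relay and a ring closure of this size onto a fully substituted alkene carbon have no precedent. Only the seven-membered ring is closed, by 7-exo-trig attack of the acyl radical on exocyclic C10, which the cage favours because the arm on C5 and the p-lobe of C10 are 1,3-diaxial on the cyclobutane. C7 is set by the chiral catalyst, and quaternary C10 by the tether, which reaches only the face of C10 anti to the C1–C3 bridge. The step needs a single aldol event at the only aldehyde (confinement of the catalyst; the two electrophilic termini of 15 cannot react with each other), hydrogen abstraction at the unhindered formyl C–H in preference to allylic and carbinol C–H, and addition at C10 instead of the sulfonyl-bearing carbon (polar match of the nucleophilic acyl radical with the β-carbon of the vinyl sulfone).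

Step 11
Reactants: 18 (7R)-7-[(tert-butyldimethylsilyl)oxy]-10-[(phenylsulfonyl)methyl]-10-demethyl-longipin-2-en-9-one
Product: 19 (7R,9R)-7-[(tert-butyldimethylsilyl)oxy]-10-[(phenylsulfonyl)methyl]-10-demethyl-longipin-2-en-9-ol
Conditions: (S)-2-methyl-CBS-oxazaborolidine (cat.), catecholborane, toluene, −78 °C
Reagents that add atoms: none
Why: Corey–Bakshi–Shibata reduction with catecholborane, which does not hydroborate the ring alkene at low temperature, delivers hydride to the ketone face fixed by the catalyst (large group quaternary C10, small group C8H2) and should give the 9R alcohol under reagent control.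

Step 12
Reactants: 19 (7R,9R)-7-[(tert-butyldimethylsilyl)oxy]-10-[(phenylsulfonyl)methyl]-10-demethyl-longipin-2-en-9-ol
Product: 20 (7R,9R)-7-[(tert-butyldimethylsilyl)oxy]longipin-2-en-9-ol
Conditions: Na(Hg), Na2HPO4, MeOH–THF, −20 °C to rt
Reagents that add atoms: none
Why: Reductive desulfonylation with sodium amalgam cleaves the C–S bond of the primary alkyl phenyl sulfone to reveal the C10 methyl, with no β-leaving group available for elimination.

Step 13
Reactants: 20 (7R,9R)-7-[(tert-butyldimethylsilyl)oxy]longipin-2-en-9-ol; 21 (2Z)-2-methylbut-2-enoic acid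
Product: 22 (7R,9R)-7-[(tert-butyldimethylsilyl)oxy]longipin-2-en-9-yl (2Z)-2-methylbut-2-enoate
Conditions: 2,4,6-trichlorobenzoyl chloride, Et3N, toluene, rt; then 20, 80 °C
Reagents that add atoms: none
Why: Yamaguchi esterification through the mixed 2,4,6-trichlorobenzoic anhydride acylates the hindered C9 alcohol with angelic acid under conditions known to preserve the Z-alkene.

Step 14
Reactants: 22 (7R,9R)-7-[(tert-butyldimethylsilyl)oxy]longipin-2-en-9-yl (2Z)-2-methylbut-2-enoate
Product: 23 (7R,9R)-7-hydroxylongipin-2-en-9-yl (2Z)-2-methylbut-2-enoate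
Conditions: HF·pyridine, THF, 0 °C to rt
Reagents that add atoms: none
Why: Fluoride cleavage of the silyl ether with HF·pyridine frees the C7 alcohol under mildly acidic conditions that should neither move nor isomerise the angelate.

Step 15
Reactants: 24 (2E)-2-methylbut-2-en-1-ol
Product: 25 [(2R,3R)-2,3-dimethyloxiran-2-yl]methanol
Conditions: Ti(OiPr)4 (cat.), D-(−)-diethyl tartrate (cat.), t-BuOOH, 4 Å molecular sieves, CH2Cl2, −20 °C
Reagents that add atoms: tert-butyl hydroperoxide, CC(C)(C)OO
Why: Sharpless asymmetric epoxidation of the E-allylic alcohol with the D-tartrate delivers oxygen to the face that gives the (2R,3R)-epoxy alcohol, the two methyl groups staying cis.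

Step 16
Reactants: 25 [(2R,3R)-2,3-dimethyloxiran-2-yl]methanol
Product: 26 (2S,3R)-2,3-dimethyloxirane-2-carboxylic acid
Conditions: RuCl3 (cat.), NaIO4, CCl4–MeCN–H2O, rt
Reagents that add atoms: sodium periodate, [Na+].[O-]I(=O)(=O)=O; water, O
Why: Ruthenium tetroxide generated in situ oxidises the primary epoxy alcohol to the glycidic acid without touching the epoxide (the descriptor at C2 changes to S only through the priority rules).

Step 17
Reactants: 23 (7R,9R)-7-hydroxylongipin-2-en-9-yl (2Z)-2-methylbut-2-enoate; 26 (2S,3R)-2,3-dimethyloxirane-2-carboxylic acid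
Product: 27 (7R,9R)-9-{[(2Z)-2-methylbut-2-enoyl]oxy}longipin-2-en-7-yl (2S,3R)-2,3-dimethyloxirane-2-carboxylate
Conditions: 2,4,6-trichlorobenzoyl chloride, Et3N, THF, rt; then 23, DMAP, toluene, 40 °C
Reagents that add atoms: none
Why: Yamaguchi esterification couples the hindered C7 alcohol with the preformed, enantiopure epoxy acid, so that no selective epoxidation is needed in the presence of the angelate.

Step 18
Reactants: 27 (7R,9R)-9-{[(2Z)-2-methylbut-2-enoyl]oxy}longipin-2-en-7-yl (2S,3R)-2,3-dimethyloxirane-2-carboxylate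
Product: 28 (4R,5S,7R,9R,10R,11R)-9-{[(2Z)-2-methylbut-2-enoyl]oxy}-1-oxolongipin-2-en-7-yl (2S,3R)-2,3-dimethyloxirane-2-carboxylate
Conditions: Rh2(cap)4 (cap = caprolactamate, cat.), t-BuOOH, K2CO3, CH2Cl2, rt
Reagents that add atoms: tert-butyl hydroperoxide, CC(C)(C)OO
Why: Dirhodium-catalysed allylic oxidation with tert-butyl hydroperoxide should oxidise the only activated ring methylene, C1 next to the trisubstituted C2=C3 alkene, to the conjugated ketone as in the oxidation of α-pinene to verbenone, while the electron-poor angelate alkene, the epoxide and the esters stay intact.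

**Compound list**

1 | 3-methylbut-3-enoic acid | C=C(C)CC(=O)O | starting material
2 | prop-2-en-1-ol | C=CCO | starting material
3 | prop-2-en-1-yl 3-methylbut-3-enoate | C=C(C)CC(=O)OCC=C | intermediate
4 | 4-methyl-3,6-dihydro-2H-pyran-2-one | CC1=CCOC(=O)C1 | intermediate
5 | 2-methylbut-1-en-3-yne | C=C(C)C#C | starting material
6 | 2-[(1E)-3-methylbuta-1,3-dien-1-yl]-1,3,2-benzodioxaborole | C=C(C)/C=C/B1Oc2ccccc2O1 | intermediate
7 | (3Z,6E)-3,8-dimethylnona-3,6,8-trienoic acid | OC(=O)C/C(C)=C\C/C=C/C(C)=C | intermediate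
8 | (3Z,6E)-3,8-dimethylnona-3,6,8-trienoyl chloride | ClC(=O)C/C(C)=C\C/C=C/C(C)=C | intermediate
9 | (3Z,6E)-3,8-dimethylnona-1,3,6,8-tetraen-1-one (vinylketene) | O=C=C/C(C)=C\C/C=C/C(C)=C | intermediate
10 | racemic 2-methyl-7-(prop-1-en-2-yl)bicyclo[3.1.1]hept-2-en-6-one, isopropenyl anti to the C2–C4 bridge (both enantiomers written) | C=C(C)[C@@H]1[C@H]2CC=C(C)[C@@H]1C2=O.C=C(C)[C@H]1[C@@H]2CC=C(C)[C@H]1C2=O | intermediate
11 | (1R,5R,7R)-2-methyl-7-(prop-1-en-2-yl)bicyclo[3.1.1]hept-2-en-6-one | C=C(C)[C@@H]1[C@H]2CC=C(C)[C@@H]1C2=O | intermediate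
12 | 2-methyl-6-[(phenylsulfonyl)methylidene]-7-(prop-1-en-2-yl)bicyclo[3.1.1]hept-2-ene, ring stereocentres as in 11, either alkene geometry | C=C(C)[C@@H]1[C@H]2CC=C(C)[C@@H]1C2=CS(=O)(=O)c1ccccc1 | intermediate
13 | 2-{2-methyl-6-[(phenylsulfonyl)methylidene]bicyclo[3.1.1]hept-2-en-7-yl}propan-1-ol, ring stereocentres as in 11, both epimers at the side-chain carbon | CC(CO)[C@@H]1[C@H]2CC=C(C)[C@@H]1C2=CS(=O)(=O)c1ccccc1 | intermediate
14 | 2-{2-methyl-6-[(phenylsulfonyl)methylidene]bicyclo[3.1.1]hept-2-en-7-yl}propanal, ring stereocentres as in 11, both epimers at the side-chain carbon | CC(C=O)[C@@H]1[C@H]2CC=C(C)[C@@H]1C2=CS(=O)(=O)c1ccccc1 | intermediate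
15 | 2-methyl-2-{2-methyl-6-[(phenylsulfonyl)methylidene]bicyclo[3.1.1]hept-2-en-7-yl}propanal, ring stereocentres as in 11 | CC(C)(C=O)[C@@H]1[C@H]2CC=C(C)[C@@H]1C2=CS(=O)(=O)c1ccccc1 | intermediate
16 | tert-butyl(ethenyloxy)dimethylsilane | C=CO[Si](C)(C)C(C)(C)C | starting material
17 | (3R)-3-[(tert-butyldimethylsilyl)oxy]-4-methyl-4-{2-methyl-6-[(phenylsulfonyl)methylidene]bicyclo[3.1.1]hept-2-en-7-yl}pentanal | O=CC[C@@H](O[Si](C)(C)C(C)(C)C)C(C)(C)[C@@H]1[C@H]2CC=C(C)[C@@H]1C2=CS(=O)(=O)c1ccccc1 | intermediate
18 | (7R)-7-[(tert-butyldimethylsilyl)oxy]-10-[(phenylsulfonyl)methyl]-10-demethyl-longipin-2-en-9-one (C4, C5, C10, C11 arranged as in 28; CH2SO2Ph in the place of the C10 methyl) | O=C1C[C@@H](O[Si](C)(C)C(C)(C)C)C(C)(C)[C@@H]2[C@H]3CC=C(C)[C@@H]2[C@]31CS(=O)(=O)c1ccccc1 | intermediate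
19 | (7R,9R)-7-[(tert-butyldimethylsilyl)oxy]-10-[(phenylsulfonyl)methyl]-10-demethyl-longipin-2-en-9-ol | O[C@@H]1C[C@@H](O[Si](C)(C)C(C)(C)C)C(C)(C)[C@@H]2[C@H]3CC=C(C)[C@@H]2[C@]31CS(=O)(=O)c1ccccc1 | intermediate
20 | (7R,9R)-7-[(tert-butyldimethylsilyl)oxy]longipin-2-en-9-ol | O[C@@H]1C[C@@H](O[Si](C)(C)C(C)(C)C)C(C)(C)[C@@H]2[C@H]3CC=C(C)[C@@H]2[C@]31C | intermediate
21 | (2Z)-2-methylbut-2-enoic acid (angelic acid) | C/C=C(/C)C(=O)O | starting material
22 | (7R,9R)-7-[(tert-butyldimethylsilyl)oxy]longipin-2-en-9-yl (2Z)-2-methylbut-2-enoate | C/C=C(/C)C(=O)O[C@@H]1C[C@@H](O[Si](C)(C)C(C)(C)C)C(C)(C)[C@@H]2[C@H]3CC=C(C)[C@@H]2[C@]31C | intermediate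
23 | (7R,9R)-7-hydroxylongipin-2-en-9-yl (2Z)-2-methylbut-2-enoate | C/C=C(/C)C(=O)O[C@@H]1C[C@@H](O)C(C)(C)[C@@H]2[C@H]3CC=C(C)[C@@H]2[C@]31C | intermediate
24 | (2E)-2-methylbut-2-en-1-ol | C/C=C(\C)CO | starting material
25 | [(2R,3R)-2,3-dimethyloxiran-2-yl]methanol | OC[C@@]1(C)O[C@@H]1C | intermediate
26 | (2S,3R)-2,3-dimethyloxirane-2-carboxylic acid | OC(=O)[C@@]1(C)O[C@@H]1C | intermediate
27 | (7R,9R)-9-{[(2Z)-2-methylbut-2-enoyl]oxy}longipin-2-en-7-yl (2S,3R)-2,3-dimethyloxirane-2-carboxylate | C/C=C(/C)C(=O)O[C@@H]1C[C@@H](OC(=O)[C@@]2(C)O[C@@H]2C)C(C)(C)[C@@H]2[C@H]3CC=C(C)[C@@H]2[C@]31C | intermediate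
28 | (4R,5S,7R,9R,10R,11R)-9-{[(2Z)-2-methylbut-2-enoyl]oxy}-1-oxolongipin-2-en-7-yl (2S,3R)-2,3-dimethyloxirane-2-carboxylate | C/C=C(/C)C(=O)O[C@@H]1C[C@@H](OC(=O)[C@@]2(C)O[C@@H]2C)C(C)(C)[C@@H]2[C@H]3C(=O)C=C(C)[C@@H]2[C@]31C | target

**Step count**

Total step count: 18. Longest linear sequence: 16 steps (steps 1 to 14, 17 and 18; steps 15 and 16 make acid 26).

**Steps most likely to fail**

Step 10 (bears the label). The photocatalytic stage may fail through hydrogen abstraction at the allylic C1 methylene or the C7 carbinol C–H instead of the formyl C–H. The acyl radical may also be reduced or lose carbon monoxide faster than it closes the ring, and the aldol stage may turn over poorly with the neopentyl aldehyde. Fallback with known chemistry, from 15 back to 18: the aldol stage alone would be run and aldehyde 17 isolated. It would be oxidised (NaClO2, NaH2PO4, 2-methylbut-2-ene) to the carboxylic acid F1, converted with (PhSe)2 and Bu3P into the Se-phenyl selenoester F2, and cyclised with Bu3SnH and AIBN in benzene at 80 °C under slow addition. This is a tin-mediated acyl-radical chain cyclisation of an acyl selenide, and it should give 18.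

Step 4. At 110 °C the vinylketene may undergo a 1,5-hydrogen shift across the doubly allylic C1 methylene, dimerise, or close in the fused instead of the bridged sense. Fallback, from 7 back to 10: the acid would be condensed with pyrrolidine (EDC, HOBt) to the amide F3. Activation with Tf2O and 2,6-di-tert-butyl-4-methylpyridine in CH2Cl2 at 0 to 40 °C would give a vinyl keteniminium ion, whose intramolecular [2+2] cycloaddition with the same alkene at much lower temperature gives the cyclobutaniminium triflate F4. Aqueous NaHCO3 would hydrolyse it to 10.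

Step 18. Radical oxidation on the last intermediate may attack the allylic methyl groups of the angelate or the carbinol C–H bonds next to the ester oxygens, or over-oxidise. Fallback, from 22 back to 28: the oxidation would be moved two steps earlier and done with CrO3 and 3,5-dimethylpyrazole in CH2Cl2 at −20 °C on the silyl ether, giving the enone F5. HF·pyridine would then give the hydroxy enone F6, and Yamaguchi esterification with 26 as in step 17 would give 28.

Further compounds
F1 | step 10 | (3R)-3-[(tert-butyldimethylsilyl)oxy]-4-methyl-4-{2-methyl-6-[(phenylsulfonyl)methylidene]bicyclo[3.1.1]hept-2-en-7-yl}pentanoic acid | OC(=O)C[C@@H](O[Si](C)(C)C(C)(C)C)C(C)(C)[C@@H]1[C@H]2CC=C(C)[C@@H]1C2=CS(=O)(=O)c1ccccc1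
F2 | step 10 | Se-phenyl (3R)-3-[(tert-butyldimethylsilyl)oxy]-4-methyl-4-{2-methyl-6-[(phenylsulfonyl)methylidene]bicyclo[3.1.1]hept-2-en-7-yl}pentaneselenoate | O=C([Se]c1ccccc1)C[C@@H](O[Si](C)(C)C(C)(C)C)C(C)(C)[C@@H]1[C@H]2CC=C(C)[C@@H]1C2=CS(=O)(=O)c1ccccc1
F3 | step 4 | 1-[(3Z,6E)-3,8-dimethylnona-3,6,8-trienoyl]pyrrolidine | O=C(C/C(C)=C\C/C=C/C(C)=C)N1CCCC1
F4 | step 4 | racemic 1-[2-methyl-7-(prop-1-en-2-yl)bicyclo[3.1.1]hept-2-en-6-ylidene]pyrrolidinium trifluoromethanesulfonate (one enantiomer written) | C=C(C)[C@@H]1[C@H]2CC=C(C)[C@@H]1C2=[N+]1CCCC1.[O-]S(=O)(=O)C(F)(F)F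
F5 | step 18 | (7R,9R)-7-[(tert-butyldimethylsilyl)oxy]-1-oxolongipin-2-en-9-yl (2Z)-2-methylbut-2-enoate | C/C=C(/C)C(=O)O[C@@H]1C[C@@H](O[Si](C)(C)C(C)(C)C)C(C)(C)[C@@H]2[C@H]3C(=O)C=C(C)[C@@H]2[C@]31C
F6 | step 18 | (7R,9R)-7-hydroxy-1-oxolongipin-2-en-9-yl (2Z)-2-methylbut-2-enoate | C/C=C(/C)C(=O)O[C@@H]1C[C@@H](O)C(C)(C)[C@@H]2[C@H]3C(=O)C=C(C)[C@@H]2[C@]31C
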